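Numbering: C1 is the lactone carbonyl, C7 the ring CH–O. Everything rests on the C4–C5 ethano bridge of the eight-membered lactone ring, flanked by C3 and by C6, which sits next to the oxygen-bearing C7. C4–C5 is acetylene: a C1–C3 silyloxypropyl cuprate adds across it (C3–C4) and the resulting (Z)-alkenyl cuprate opens (R)-benzyl glycidyl ether at its terminal carbon (C5–C6), so one operation joins three small components and delivers C7 from the chiral pool. The cis C4=C5 bond then serves as a temporary fold for eight-membered lactonisation and is hydrogenated away; cyclopropanation and alkenylzinc addition complete the target.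

Key step: step 1

Remark: carbons are numbered C1 (lactone carbonyl) to C22 (terminal methyl); C8–C10 form the cyclopropane (C9 is its CH2), C11 and C14 are the carbinols. The chiral controllers (4S,5S)-dioxaborolane ligand, (S)-Alpine-borane and (+)-MIB are treated as purchasable reagents.

Step 1
Reactants: 1 tert-butyl(3-iodopropoxy)dimethylsilane; 2 acetylene; 3 (R)-benzyl glycidyl ether
Product: 7 (2R,4Z)-1-(benzyloxy)-8-[(tert-butyldimethylsilyl)oxy]oct-4-en-2-ol, via organolithium 4 (not isolated), via lithium dialkylcuprate 5 (not isolated), via lithium dialkenylcuprate 6 (not isolated)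
Conditions: 1 (2 equiv), t-BuLi (4 equiv), Et2O, −78 °C; CuBr·SMe2 (1 equiv), −45 °C; 2 (2 equiv), −50 → −25 °C; 3 (0.8 equiv), Et2O/THF, −30 → 0 °C; aq. NH4Cl/NH3
Reagents that add atoms: none
Why: Iodine–lithium exchange and transmetalation to copper give dialkylcuprate 5, which adds syn across acetylene so that C3 bonds to C4 and a (Z)-alkenyl cuprate 6 results; 6 then opens epoxide 3 by SN2 attack at its unsubstituted carbon, forming C5–C6 in the same flask. The closest known reaction type is the Normant carbocupration of acetylene followed by epoxide alkylation of the (Z)-alkenyl cuprate, a one-pot three-component coupling. No ring is closed in this step (the oxirane is opened). No new stereocentre is created: C7 is carried over unchanged from 3 because the bond is made at the neighbouring CH2, and the cis geometry of C4=C5 follows from the syn addition. The step needs single insertion of acetylene and attack at the terminal epoxide carbon; the first is secured by keeping the carbocupration below −25 °C with two equivalents of acetylene per copper, the second by the steric bias of the monosubstituted oxirane.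

Step 2
Reactants: 7 (2R,4Z)-1-(benzyloxy)-8-[(tert-butyldimethylsilyl)oxy]oct-4-en-2-ol
Product: 8 (4Z,7R)-8-(benzyloxy)oct-4-ene-1,7-diol
Conditions: CSA (10 mol%), MeOH, 0 °C
Reagents that add atoms: none
Why: Acid-catalysed methanolysis of a silyl ether should remove the unhindered primary TBS group while the benzyl ether and the cis alkene stay untouched.

Step 3
Reactants: 8 (4Z,7R)-8-(benzyloxy)oct-4-ene-1,7-diol
Product: 10 (4Z,7R)-8-(benzyloxy)-7-hydroxyoct-4-enoic acid, via hydroxy aldehyde 9 (not isolated)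
Conditions: TEMPO (cat.), PhI(OAc)2 (2.2 equiv), MeCN/H2O, rt
Reagents that add atoms: water – O
Why: The oxoammonium (TEMPO/PhI(OAc)2) oxidation is selective for the primary alcohol and should carry it through the aldehyde hydrate to the acid, leaving the secondary C7 hydroxyl free for ring closure.

Step 4
Reactants: 10 (4Z,7R)-8-(benzyloxy)-7-hydroxyoct-4-enoic acid
Product: 12 (5Z,8R)-8-[(benzyloxy)methyl]-3,4,7,8-tetrahydro-2H-oxocin-2-one, via mixed anhydride 11 (not isolated)
Conditions: 2,4,6-Cl3C6H2COCl, Et3N, THF, rt; then slow addition to DMAP, toluene, 100 °C, high dilution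
Reagents that add atoms: none
Why: Yamaguchi lactonisation should close the eight-membered ring by attack of the C7 hydroxyl on the activated acyl group (retention at C7), the cis C4=C5 bond bringing the chain ends together and removing transannular strain.

Step 5
Reactants: 12 (5Z,8R)-8-[(benzyloxy)methyl]-3,4,7,8-tetrahydro-2H-oxocin-2-one
Product: 13 (8R)-8-(hydroxymethyl)oxocan-2-one
Conditions: H2 (1 atm), Pd/C, EtOAc, rt
Reagents that add atoms: none
Why: Heterogeneous catalytic hydrogenation should saturate the C4=C5 bond, whose folding role is over, and hydrogenolyse the benzyl ether in the same operation without touching C7.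

Step 6
Reactants: 13 (8R)-8-(hydroxymethyl)oxocan-2-one
Product: 14 (8R)-2-oxooxocane-8-carbaldehyde
Conditions: Dess–Martin periodinane, NaHCO3, CH2Cl2, 0 °C → rt
Reagents that add atoms: none
Why: Buffered Dess–Martin oxidation should give the α-acyloxy aldehyde under neutral conditions that do not epimerise C7.

Step 7
Reactants: 14 (8R)-2-oxooxocane-8-carbaldehyde
Product: 15 (2E)-3-[(8R)-2-oxooxocan-8-yl]prop-2-enal
Conditions: Ph3P=CHCHO (1.05 equiv), toluene, 60 °C
Reagents that add atoms: (triphenylphosphoranylidene)acetaldehyde – O=CC=P(c1ccccc1)(c1ccccc1)c1ccccc1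
Why: Wittig olefination with the stabilised formylmethylene ylide should give the E-enal (C8=C10) and is non-basic enough to leave the lactone and C7 intact.

Step 8
Reactants: 15 (2E)-3-[(8R)-2-oxooxocan-8-yl]prop-2-enal
Product: 16 (8R)-8-[(1E)-3-hydroxyprop-1-en-1-yl]oxocan-2-one
Conditions: NaBH4, CeCl3·7H2O, MeOH, −40 °C
Reagents that add atoms: none
Why: Luche reduction should reduce the enal carbonyl in 1,2-fashion to the E-allylic alcohol while the lactone is not attacked at low temperature.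

Step 9
Reactants: 16 (8R)-8-[(1E)-3-hydroxyprop-1-en-1-yl]oxocan-2-one
Product: 17 (8R)-8-[(1R,2R)-2-(hydroxymethyl)cyclopropyl]oxocan-2-one
Conditions: Et2Zn, CH2I2, DME, CH2Cl2, −10 °C; (4S,5S)-2-butyl-N,N,N′,N′-tetramethyl-1,3,2-dioxaborolane-4,5-dicarboxamide (1.2 equiv), → rt
Reagents that add atoms: diiodomethane – ICI
Why: In the Charette asymmetric Simmons–Smith cyclopropanation the zinc alkoxide of 16 binds the chiral dioxaborolane, which directs CH2 transfer to one alkene face, so C8 and C10 should be set under reagent control (the (4S,5S) ligand is the antipode of the one that turns cinnamyl alcohol into the (S,S)-cyclopropane) and the E geometry becomes the trans ring.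

Step 10
Reactants: 17 (8R)-8-[(1R,2R)-2-(hydroxymethyl)cyclopropyl]oxocan-2-one
Product: 18 (1R,2R)-2-[(8R)-2-oxooxocan-8-yl]cyclopropane-1-carbaldehyde
Conditions: Dess–Martin periodinane, NaHCO3, CH2Cl2, 0 °C → rt
Reagents that add atoms: none
Why: Dess–Martin oxidation should give the trans-cyclopropanecarbaldehyde (C11) without disturbing the cyclopropane stereocentres.

Step 11
Reactants: 19 (3Z,6Z)-nona-3,6-dien-1-ol
Product: 20 (3Z,6Z)-nona-3,6-dienal
Conditions: Dess–Martin periodinane, NaHCO3, CH2Cl2, 0 °C; used crude at once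
Reagents that add atoms: none
Why: Buffered Dess–Martin oxidation is base-free, so the skipped diene should not slide into conjugation with the new aldehyde (C14).

Step 12
Reactants: 20 (3Z,6Z)-nona-3,6-dienal
Product: 21 rac-(5Z,8Z)-undeca-5,8-dien-1-yn-3-ol
Conditions: HC≡CMgBr, THF, −78 °C; aq. NH4Cl
Reagents that add atoms: ethynylmagnesium bromide – C#C[Mg]Br
Why: Grignard 1,2-addition at low temperature should outrun enolisation and install C12–C13 as the terminal alkyne.

Step 13
Reactants: 21 rac-(5Z,8Z)-undeca-5,8-dien-1-yn-3-ol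
Product: 22 (5Z,8Z)-undeca-5,8-dien-1-yn-3-one
Conditions: Dess–Martin periodinane, NaHCO3, CH2Cl2, 0 °C
Reagents that add atoms: none
Why: Dess–Martin oxidation of the propargylic alcohol should give the ynone under neutral conditions that keep the Z,Z-diene out of conjugation.

Step 14
Reactants: 22 (5Z,8Z)-undeca-5,8-dien-1-yn-3-one
Product: 23 (3S,5Z,8Z)-undeca-5,8-dien-1-yn-3-ol
Conditions: (S)-Alpine-borane, THF, 0 °C → rt; then ethanolamine
Reagents that add atoms: none
Why: Midland reduction transfers the pinanyl hydride through a cyclic transition state that places the slim ethynyl group in the crowded position, so the reagent from (−)-α-pinene should set C14 as S.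

Step 15
Reactants: 23 (3S,5Z,8Z)-undeca-5,8-dien-1-yn-3-ol
Product: 24 tert-butyldimethyl{[(3S,5Z,8Z)-undeca-5,8-dien-1-yn-3-yl]oxy}silane
Conditions: TBSCl, imidazole, DMF, rt
Reagents that add atoms: tert-butyldimethylsilyl chloride – CC(C)(C)[Si](C)(C)Cl
Why: Standard imidazole-promoted silylation should protect the C14 hydroxyl for the organometallic coupling.

Step 16
Reactants: 24 tert-butyldimethyl{[(3S,5Z,8Z)-undeca-5,8-dien-1-yn-3-yl]oxy}silane; 18 (1R,2R)-2-[(8R)-2-oxooxocan-8-yl]cyclopropane-1-carbaldehyde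
Product: 27 (8R)-8-{(1R,2R)-2-[(1R,2E,4S,6Z,9Z)-4-[(tert-butyldimethylsilyl)oxy]-1-hydroxydodeca-2,6,9-trien-1-yl]cyclopropyl}oxocan-2-one, via alkenylborane 25 (not isolated), via alkenylzinc 26 (not isolated)
Conditions: Cy2BH (from BH3·SMe2, cyclohexene), toluene, 0 °C → rt; Me2Zn, −78 °C; (+)-MIB (10 mol%), 18, −30 → 0 °C; aq. NH4Cl
Reagents that add atoms: none
Why: Syn hydroboration of the terminal alkyne gives the (E)-alkenylborane, boron-to-zinc exchange gives the alkenylzinc, and in this catalytic asymmetric alkenylzinc addition the amino alcohol (+)-MIB should direct attack to the Re face of aldehyde 18, setting C11 as R under ligand control and C12=C13 as E, with the lactone inert to organozinc.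

Step 17
Reactants: 27 (8R)-8-{(1R,2R)-2-[(1R,2E,4S,6Z,9Z)-4-[(tert-butyldimethylsilyl)oxy]-1-hydroxydodeca-2,6,9-trien-1-yl]cyclopropyl}oxocan-2-one
Product: 28 (8R)-8-{(1R,2R)-2-[(1R,2E,4S,6Z,9Z)-1,4-dihydroxydodeca-2,6,9-trien-1-yl]cyclopropyl}oxocan-2-one (CNP0227294.1)
Conditions: HF·pyridine, pyridine, THF, 0 °C → rt
Reagents that add atoms: none
Why: Buffered fluoride desilylation should free the C14 hydroxyl without opening the lactone or ionising the allylic alcohols.

Compound list
1 | tert-butyl(3-iodopropoxy)dimethylsilane | CC(C)(C)[Si](C)(C)OCCCI | starting material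
2 | acetylene | C#C | starting material
3 | (R)-benzyl glycidyl ether, (R)-2-[(benzyloxy)methyl]oxirane | C1O[C@H]1COCc1ccccc1 | starting material
4 | [3-(tert-butyldimethylsilyloxy)propyl]lithium | [Li]CCCO[Si](C)(C)C(C)(C)C | intermediate
5 | lithium bis[3-(tert-butyldimethylsilyloxy)propyl]cuprate | [Li+].CC(C)(C)[Si](C)(C)OCCC[Cu-]CCCO[Si](C)(C)C(C)(C)C | intermediate
6 | lithium bis[(Z)-5-(tert-butyldimethylsilyloxy)pent-1-en-1-yl]cuprate | [Li+].CC(C)(C)[Si](C)(C)OCCC/C=C\[Cu-]/C=C\CCCO[Si](C)(C)C(C)(C)C | intermediate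
7 | (2R,4Z)-1-(benzyloxy)-8-[(tert-butyldimethylsilyl)oxy]oct-4-en-2-ol | O[C@@H](COCc1ccccc1)C/C=C\CCCO[Si](C)(C)C(C)(C)C | intermediate
8 | (4Z,7R)-8-(benzyloxy)oct-4-ene-1,7-diol | O[C@@H](COCc1ccccc1)C/C=C\CCCO | intermediate
9 | (4Z,7R)-8-(benzyloxy)-7-hydroxyoct-4-enal | O[C@@H](COCc1ccccc1)C/C=C\CCC=O | intermediate
10 | (4Z,7R)-8-(benzyloxy)-7-hydroxyoct-4-enoic acid | O[C@@H](COCc1ccccc1)C/C=C\CCC(=O)O | intermediate
11 | (4Z,7R)-8-(benzyloxy)-7-hydroxyoct-4-enoic 2,4,6-trichlorobenzoic anhydride | O[C@@H](COCc1ccccc1)C/C=C\CCC(=O)OC(=O)c1c(Cl)cc(Cl)cc1Cl | intermediate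
12 | (5Z,8R)-8-[(benzyloxy)methyl]-3,4,7,8-tetrahydro-2H-oxocin-2-one | O=C1CC/C=C\C[C@H](COCc2ccccc2)O1 | intermediate
13 | (8R)-8-(hydroxymethyl)oxocan-2-one | O=C1CCCCC[C@H](CO)O1 | intermediate
14 | (8R)-2-oxooxocane-8-carbaldehyde | O=C1CCCCC[C@H](C=O)O1 | intermediate
15 | (2E)-3-[(8R)-2-oxooxocan-8-yl]prop-2-enal | O=C1CCCCC[C@H](/C=C/C=O)O1 | intermediate
16 | (8R)-8-[(1E)-3-hydroxyprop-1-en-1-yl]oxocan-2-one | O=C1CCCCC[C@H](/C=C/CO)O1 | intermediate
17 | (8R)-8-[(1R,2R)-2-(hydroxymethyl)cyclopropyl]oxocan-2-one | OC[C@@H]1C[C@H]1[C@H]1CCCCCC(=O)O1 | intermediate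
18 | (1R,2R)-2-[(8R)-2-oxooxocan-8-yl]cyclopropane-1-carbaldehyde | O=C[C@@H]1C[C@H]1[C@H]1CCCCCC(=O)O1 | intermediate
19 | (3Z,6Z)-nona-3,6-dien-1-ol | CC/C=C\C/C=C\CCO | starting material
20 | (3Z,6Z)-nona-3,6-dienal | CC/C=C\C/C=C\CC=O | intermediate
21 | rac-(5Z,8Z)-undeca-5,8-dien-1-yn-3-ol | CC/C=C\C/C=C\CC(O)C#C | intermediate
22 | (5Z,8Z)-undeca-5,8-dien-1-yn-3-one | CC/C=C\C/C=C\CC(=O)C#C | intermediate
23 | (3S,5Z,8Z)-undeca-5,8-dien-1-yn-3-ol | CC/C=C\C/C=C\C[C@H](O)C#C | intermediate
24 | tert-butyldimethyl{[(3S,5Z,8Z)-undeca-5,8-dien-1-yn-3-yl]oxy}silane | CC/C=C\C/C=C\C[C@H](O[Si](C)(C)C(C)(C)C)C#C | intermediate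
25 | dicyclohexyl{(1E,3S,5Z,8Z)-3-[(tert-butyldimethylsilyl)oxy]undeca-1,5,8-trien-1-yl}borane | CC/C=C\C/C=C\C[C@H](O[Si](C)(C)C(C)(C)C)/C=C/B(C1CCCCC1)C1CCCCC1 | intermediate
26 | methyl{(1E,3S,5Z,8Z)-3-[(tert-butyldimethylsilyl)oxy]undeca-1,5,8-trien-1-yl}zinc | CC/C=C\C/C=C\C[C@H](O[Si](C)(C)C(C)(C)C)/C=C/[Zn]C | intermediate
27 | (8R)-8-{(1R,2R)-2-[(1R,2E,4S,6Z,9Z)-4-[(tert-butyldimethylsilyl)oxy]-1-hydroxydodeca-2,6,9-trien-1-yl]cyclopropyl}oxocan-2-one | CC/C=C\C/C=C\C[C@H](O[Si](C)(C)C(C)(C)C)/C=C/[C@@H](O)[C@@H]1C[C@H]1[C@H]1CCCCCC(=O)O1 | intermediate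
28 | (8R)-8-{(1R,2R)-2-[(1R,2E,4S,6Z,9Z)-1,4-dihydroxydodeca-2,6,9-trien-1-yl]cyclopropyl}oxocan-2-one (CNP0227294.1) | CC/C=C\C/C=C\C[C@H](O)/C=C/[C@@H](O)[C@@H]1C[C@H]1[C@H]1CCCCCC(=O)O1 | target

Total step count: 17 (steps 1–10 lactone–cyclopropane aldehyde, steps 11–15 side-chain alkyne, steps 16–17 union and deprotection).
Longest linear sequence: 12 steps (steps 1–10, 16, 17).

Steps most likely to fail

Step 1. The alkenyl cuprate may take up a second acetylene, or it may open the epoxide so slowly that it decomposes thermally first. The fallback sets out from 3 and builds the same two bonds one after the other. Lithium acetylide (LiC≡CH·H2NCH2CH2NH2, DMSO) opens 3 to (2R)-1-(benzyloxy)pent-4-yn-2-ol F1. Its alkoxide–acetylide dianion (n-BuLi, 2 equiv, THF/DMPU) is C-alkylated with iodide 1 to (2R)-1-(benzyloxy)-8-[(tert-butyldimethylsilyl)oxy]oct-4-yn-2-ol F2. Semihydrogenation (H2, Pd/CaCO3 poisoned with Pb(OAc)2, quinoline) then returns to 7.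

Step 4. Intermolecular acylation (diolide and oligomer formation) may outrun closure of the eight-membered ring. The fallback closes the same C–O bond by activating the alcohol and not the acid, so it needs the C7 epimer. It sets out from 1 and 2 and repeats steps 1–3 with (S)-benzyl glycidyl ether F3 in place of 3. This gives (2S,4Z)-1-(benzyloxy)-8-[(tert-butyldimethylsilyl)oxy]oct-4-en-2-ol F4, then (4Z,7S)-8-(benzyloxy)oct-4-ene-1,7-diol F5, then, by way of (4Z,7S)-8-(benzyloxy)-7-hydroxyoct-4-enal F6 (not isolated), (4Z,7S)-8-(benzyloxy)-7-hydroxyoct-4-enoic acid F7. Mitsunobu lactonisation (PPh3, DIAD, toluene, high dilution) displaces the activated C7 hydroxyl with the carboxylate under inversion and comes back to the route at 12.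

Step 16. Facial discrimination at the aldehyde may be poor, giving C11 epimers, and methyl transfer from zinc may compete with alkenyl transfer. The fallback sets out from 18 and 26 and moves the stereocontrol from C–C bond formation to a ketone reduction. The addition is run without ligand and gives 27 mixed with its epimer (8R)-8-{(1R,2R)-2-[(1S,2E,4S,6Z,9Z)-4-[(tert-butyldimethylsilyl)oxy]-1-hydroxydodeca-2,6,9-trien-1-yl]cyclopropyl}oxocan-2-one F8. Dess–Martin oxidation of the mixture converges on the enone (8R)-8-{(1R,2R)-2-[(2E,4S,6Z,9Z)-4-[(tert-butyldimethylsilyl)oxy]dodeca-2,6,9-trienoyl]cyclopropyl}oxocan-2-one F9. Corey–Bakshi–Shibata reduction (2-methyl-CBS-oxazaborolidine, its enantiomer chosen to set C11 as R; catecholborane, −78 °C) then returns to 27. The enantiomer to use depends on whether, as in simple enones, the alkenyl group acts as the larger substituent; this sense would need to be confirmed.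

Further compounds
F1 | step 1 | (2R)-1-(benzyloxy)pent-4-yn-2-ol | O[C@@H](COCc1ccccc1)CC#C
F2 | step 1 | (2R)-1-(benzyloxy)-8-[(tert-butyldimethylsilyl)oxy]oct-4-yn-2-ol | O[C@@H](COCc1ccccc1)CC#CCCCO[Si](C)(C)C(C)(C)C
F3 | step 4 | (S)-benzyl glycidyl ether | C1O[C@@H]1COCc1ccccc1
F4 | step 4 | (2S,4Z)-1-(benzyloxy)-8-[(tert-butyldimethylsilyl)oxy]oct-4-en-2-ol | O[C@H](COCc1ccccc1)C/C=C\CCCO[Si](C)(C)C(C)(C)C
F5 | step 4 | (4Z,7S)-8-(benzyloxy)oct-4-ene-1,7-diol | O[C@H](COCc1ccccc1)C/C=C\CCCO
F6 | step 4 | (4Z,7S)-8-(benzyloxy)-7-hydroxyoct-4-enal | O[C@H](COCc1ccccc1)C/C=C\CCC=O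
F7 | step 4 | (4Z,7S)-8-(benzyloxy)-7-hydroxyoct-4-enoic acid | O[C@H](COCc1ccccc1)C/C=C\CCC(=O)O
F8 | step 16 | (8R)-8-{(1R,2R)-2-[(1S,2E,4S,6Z,9Z)-4-[(tert-butyldimethylsilyl)oxy]-1-hydroxydodeca-2,6,9-trien-1-yl]cyclopropyl}oxocan-2-one | CC/C=C\C/C=C\C[C@H](O[Si](C)(C)C(C)(C)C)/C=C/[C@H](O)[C@@H]1C[C@H]1[C@H]1CCCCCC(=O)O1
F9 | step 16 | (8R)-8-{(1R,2R)-2-[(2E,4S,6Z,9Z)-4-[(tert-butyldimethylsilyl)oxy]dodeca-2,6,9-trienoyl]cyclopropyl}oxocan-2-one | CC/C=C\C/C=C\C[C@H](O[Si](C)(C)C(C)(C)C)/C=C/C(=O)[C@@H]1C[C@H]1[C@H]1CCCCCC(=O)O1
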